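**Retrosynthetic overview**

1. Compound flow: 1 → 2 → 3 → 4 → 5 → 6 → 7 → 8 → 9 → 10 (2, 4, 5 and 7 are not isolated). Every stereocentre except C1 and the re-made C3–O is bought in gibberellic acid 1.
2. 10 ⇐ 9: the 1α-hydroxyl comes from a C1 ketone by hydride delivery from the axial 3β-hydroxyl (1,3-anti).
3. 9 ⇐ 8 ⇐ 6: the C3–O bond is made on the β face by a photochemical peroxide-relay oxidation/epoxidation of the transposed allylic alcohol; the oxirane is then opened at C2.
4. 6 ⇐ 3 ⇐ 1: the C1–O bond is made by the same photochemical relay on 1; a Wharton transposition moves the double bond from C1=C2 to C2=C3.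
5. Rings: the four carbocycles (rings A to D) and the γ-lactone are never broken. Only two transient oxiranes are formed, first at C1–C2 (step 1), then at C2–C3 (step 3), and each is opened again.

Assumption: gibberellin numbering is used and α means the face of ring A that carries the 19,10-lactone bridge (β the opposite face), so the target is read as 1α,3β,13-trihydroxy-20-norgibberell-16-ene-7,19-dioic acid 19,10-lactone; gibberellic acid (GA3, a bulk fermentation product) is taken as the commercial chiral starting material and is used as the free acid throughout.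

**Route**

Step 1
Reactants: 1 gibberellic acid (GA3; 3β,13-dihydroxy-20-norgibberella-1,16-diene-7,19-dioic acid 19,10-lactone)
Product: 3 1β,2β-epoxy-13-hydroxy-3-oxo-20-norgibberell-16-ene-7,19-dioic acid 19,10-lactone, via 3-dehydrogibberellic acid 2 (not isolated)
Conditions: 2-ethylanthraquinone (10 mol %), O2 (1 atm), t-BuOH, 405 nm LEDs, 20 °C; then dark, DBU (2.5 equiv), 0 → 20 °C; Na2S2O3 wash, citric acid work-up
Reagents that add atoms: dioxygen, O=O
Why: Proposed new method: a photochemical peroxide relay – triplet 2-ethylanthraquinone abstracts the weak, hydridic C3–H of the allylic carbinol (the 13-hydroxyl is tertiary and has no such hydrogen), O2 reoxidises the anthrahydroquinone as in the anthraquinone process and releases one equivalent of H2O2, and DBU then turns this H2O2 into HOO−, which adds to C1 of enone 2 from the β face (the α face is closed by the lactone oxygen on C10) and closes to the 1β,2β-oxirane in a nucleophilic Weitz–Scheffer epoxidation that leaves the electron-rich C16 methylene untouched; the closest known reactions are anthraquinone-photocatalysed aerobic oxidation of alcohols and alkaline H2O2 epoxidation of enones, which have not been coupled so that the substrate's own carbinol hydrogen pays for the epoxide oxygen.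

Step 2
Reactants: 3 1β,2β-epoxy-13-hydroxy-3-oxo-20-norgibberell-16-ene-7,19-dioic acid 19,10-lactone
Product: 6 1β,13-dihydroxy-20-norgibberella-2,16-diene-7,19-dioic acid 19,10-lactone (1β-hydroxy-GA5), via epoxy hydrazone 4 (not isolated), via alkenyl diazene 5 (not isolated)
Conditions: N2H4·H2O (3 equiv), AcOH (0.3 equiv), degassed MeOH, Ar, 0 → 20 °C
Reagents that add atoms: none
Why: Wharton transposition: the C3 hydrazone 4 tautomerises with opening of the oxirane to the alkenyl diazene 5, which loses N2 to leave C3–H and the C2=C3 double bond, while the C1–O bond made in step 1 is never broken (the oxygen stays 1β) and the oxygen-free medium prevents diimide reduction of the alkenes.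

Step 3
Reactants: 6 1β,13-dihydroxy-20-norgibberella-2,16-diene-7,19-dioic acid 19,10-lactone
Product: 8 2β,3β-epoxy-13-hydroxy-1-oxo-20-norgibberell-16-ene-7,19-dioic acid 19,10-lactone, via 1-oxo enone 7 (not isolated)
Conditions: 2-ethylanthraquinone (10 mol %), O2 (1 atm), t-BuOH, 405 nm LEDs, 20 °C; then dark, DBU (2.5 equiv), 0 → 20 °C; Na2S2O3 wash, citric acid work-up
Reagents that add atoms: dioxygen, O=O
Why: Proposed new method: the same photochemical peroxide relay on the transposed allylic alcohol – hydrogen abstraction at the C1 carbinol gives enone 7 and one equivalent of H2O2, and HOO− then attacks C3 from the β face, because the α face is shielded by the axial C19 carbonyl on C4 and the lactone bridge, so that ring closure gives the 2β,3β-oxirane and fixes the new C3–O bond as β by substrate control; the closest known reactions are again anthraquinone-photocatalysed aerobic alcohol oxidation and Weitz–Scheffer epoxidation run as separate operations.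

Step 4
Reactants: 8 2β,3β-epoxy-13-hydroxy-1-oxo-20-norgibberell-16-ene-7,19-dioic acid 19,10-lactone
Product: 9 3β,13-dihydroxy-1-oxo-20-norgibberell-16-ene-7,19-dioic acid 19,10-lactone (1-oxo-GA1)
Conditions: (C5H5)2TiCl2 (3 equiv), Zn dust (6 equiv), THF, 20 °C; then 8, THF–MeOH, −20 → 0 °C; cold 0.5 M HCl work-up
Reagents that add atoms: none
Why: Titanocene-mediated reductive opening of an α,β-epoxy ketone: (C5H5)2TiCl (trivalent titanium) cleaves the C2–O bond next to the carbonyl by single-electron transfer and the C2 radical is reduced and protonated, so C3 keeps its β oxygen as a free hydroxyl, while this mild reagent reduces neither the ketone, the C10–O bond α to it, the lactone nor the alkene.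

Step 5
Reactants: 9 3β,13-dihydroxy-1-oxo-20-norgibberell-16-ene-7,19-dioic acid 19,10-lactone
Product: 10 1α,3β,13-trihydroxy-20-norgibberell-16-ene-7,19-dioic acid 19,10-lactone (1α-hydroxy-GA1, CNP0252949.2)
Conditions: Me4NBH(OAc)3 (5 equiv), MeCN–AcOH (1:1), −25 → 0 °C
Reagents that add atoms: none
Why: Evans–Saksena hydroxyl-directed reduction: the axial 3β-hydroxyl exchanges onto boron and delivers hydride intramolecularly to the β (axial) face of the C1 ketone through a chair six-membered transition state, which gives the equatorial 1α-alcohol (1,3-anti diol), while the lactone, the acid and the alkene are inert to this reagent.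

**Compound list**

1 | gibberellic acid (GA3; 3β,13-dihydroxy-20-norgibberella-1,16-diene-7,19-dioic acid 19,10-lactone) | C=C1C[C@]23C[C@@]1(O)CC[C@H]2[C@@]12OC(=O)[C@@](C)([C@H]1[C@@H]3C(=O)O)[C@@H](O)C=C2 | starting material
2 | 3-dehydrogibberellic acid (13-hydroxy-3-oxo-20-norgibberella-1,16-diene-7,19-dioic acid 19,10-lactone) | C=C1C[C@]23C[C@@]1(O)CC[C@H]2[C@@]12OC(=O)[C@@](C)([C@H]1[C@@H]3C(=O)O)C(=O)C=C2 | intermediate
3 | 1β,2β-epoxy-13-hydroxy-3-oxo-20-norgibberell-16-ene-7,19-dioic acid 19,10-lactone | C=C1C[C@]23C[C@@]1(O)CC[C@H]2[C@@]12OC(=O)[C@@](C)([C@H]1[C@@H]3C(=O)O)C(=O)[C@H]4O[C@H]42 | intermediate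
4 | epoxy hydrazone (3-hydrazone of 3, C3=N–NH2, oxirane intact) | C=C1C[C@]23C[C@@]1(O)CC[C@H]2[C@@]12OC(=O)[C@@](C)([C@H]1[C@@H]3C(=O)O)C(=NN)[C@H]4O[C@H]42 | intermediate
5 | alkenyl diazene (3-diazenyl-1β,13-dihydroxy-20-norgibberella-2,16-diene-7,19-dioic acid 19,10-lactone) | C=C1C[C@]23C[C@@]1(O)CC[C@H]2[C@@]12OC(=O)[C@@](C)([C@H]1[C@@H]3C(=O)O)C(N=N)=C[C@H]2O | intermediate
6 | 1β,13-dihydroxy-20-norgibberella-2,16-diene-7,19-dioic acid 19,10-lactone (1β-hydroxy-GA5) | C=C1C[C@]23C[C@@]1(O)CC[C@H]2[C@@]12OC(=O)[C@@](C)([C@H]1[C@@H]3C(=O)O)C=C[C@H]2O | intermediate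
7 | 1-oxo enone (13-hydroxy-1-oxo-20-norgibberella-2,16-diene-7,19-dioic acid 19,10-lactone) | C=C1C[C@]23C[C@@]1(O)CC[C@H]2[C@@]12OC(=O)[C@@](C)([C@H]1[C@@H]3C(=O)O)C=CC2=O | intermediate
8 | 2β,3β-epoxy-13-hydroxy-1-oxo-20-norgibberell-16-ene-7,19-dioic acid 19,10-lactone | C=C1C[C@]23C[C@@]1(O)CC[C@H]2[C@@]12OC(=O)[C@@](C)([C@H]1[C@@H]3C(=O)O)[C@H]4O[C@H]4C2=O | intermediate
9 | 3β,13-dihydroxy-1-oxo-20-norgibberell-16-ene-7,19-dioic acid 19,10-lactone (1-oxo-GA1) | C=C1C[C@]23C[C@@]1(O)CC[C@H]2[C@@]12OC(=O)[C@@](C)([C@H]1[C@@H]3C(=O)O)[C@@H](O)CC2=O | intermediate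
10 | 1α,3β,13-trihydroxy-20-norgibberell-16-ene-7,19-dioic acid 19,10-lactone (1α-hydroxy-GA1, CNP0252949.2) | C=C1C[C@]23C[C@@]1(O)CC[C@H]2[C@@]12OC(=O)[C@@](C)([C@H]1[C@@H]3C(=O)O)[C@@H](O)C[C@@H]2O | target

**Step count and risks**

Total step count: 5. Longest linear sequence: 5 steps (fully linear from 1).

The three steps most likely to fail:

Step 1 (proposed new method). The relay delivers only one equivalent of H2O2, so any peroxide lost leaves enone 2 unepoxidised. The anthraquinone triplet may also attack the C16 methylene or sensitise enone 2. Unreacted 1 and the β-keto lactone of 3 are both base-sensitive once DBU is added. The fallback sets out from 1 and comes back at 3, using known chemistry. It gives up the relay and the light, and separates hydrogen removal from oxygen delivery into two dark reactions with external stoichiometric oxidants. Compound 1 is oxidised with activated MnO2 in acetone at 20 °C to enone 2, which is isolated. Enone 2 is then epoxidised with tert-butyl hydroperoxide and DBU in CH2Cl2 at 0 °C to give 3. No new compound is made.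

Step 3 (proposed new method). The same relay risks apply. In addition, the C1 ketyl-type radical sits next to the C10–O bond, and 8 must not see excess base. The fallback sets out from 6 and comes back at 9, using known chemistry, and installs the C3 oxygen through boron instead of an oxirane. Compound 6 is oxidised with activated MnO2 to enone 7, which is isolated. Conjugate borylation of 7 (CuCl 10 mol %, xantphos 10 mol %, NaOtBu, B2pin2, MeOH, THF, 20 °C) adds boron to C3 from the open β face and gives 13-hydroxy-1-oxo-3β-(4,4,5,5-tetramethyl-1,3,2-dioxaborolan-2-yl)-20-norgibberell-16-ene-7,19-dioic acid 19,10-lactone F3. Oxidation with NaBO3·4H2O in THF–H2O, with retention at C3, gives 9 directly. Compound 8 and step 4 are bypassed.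

Step 2 (Wharton transposition). Yields of this reaction are often moderate. Hydrazine may attack the hindered lactone or the β-keto lactone, and traces of oxidant would give diimide. The fallback sets out from 1 and comes back at 6, using known chemistry; it replaces the hydrazone chemistry by a radical deoxygenative fragmentation and needs neither 2 nor 3. Hydroxyl-directed epoxidation of 1 (VO(acac)2 5 mol %, tert-butyl hydroperoxide, CH2Cl2, 0 °C) is delivered syn to the 3β-hydroxyl; the bridgehead 13-hydroxyl lies near the plane of the C16 alkene and cannot direct. This gives 1β,2β-epoxy-3β,13-dihydroxy-20-norgibberell-16-ene-7,19-dioic acid 19,10-lactone F1. Treatment with 1,1'-thiocarbonyldiimidazole and DMAP (the acyl imidazole at C7 is hydrolysed on aqueous work-up) gives the 3-O-(imidazol-1-ylthiocarbonyl) ester of F1, named 1β,2β-epoxy-13-hydroxy-3β-(imidazol-1-ylthiocarbonyloxy)-20-norgibberell-16-ene-7,19-dioic acid 19,10-lactone F2. Bu3SnH and AIBN in toluene at 80 °C generate the C3 radical, which opens the oxirane at C2–O; the resulting C1 alkoxy radical takes hydrogen from the stannane to give 6.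

**Further compounds**

F0 | step 1 | none | none
F1 | step 2 | 1β,2β-epoxy-3β,13-dihydroxy-20-norgibberell-16-ene-7,19-dioic acid 19,10-lactone | C=C1C[C@]23C[C@@]1(O)CC[C@H]2[C@@]12OC(=O)[C@@](C)([C@H]1[C@@H]3C(=O)O)[C@@H](O)[C@H]4O[C@H]42
F2 | step 2 | 1β,2β-epoxy-13-hydroxy-3β-(imidazol-1-ylthiocarbonyloxy)-20-norgibberell-16-ene-7,19-dioic acid 19,10-lactone | C=C1C[C@]23C[C@@]1(O)CC[C@H]2[C@@]12OC(=O)[C@@](C)([C@H]1[C@@H]3C(=O)O)[C@@H](OC(=S)n4ccnc4)[C@H]5O[C@H]52
F3 | step 3 | 13-hydroxy-1-oxo-3β-(4,4,5,5-tetramethyl-1,3,2-dioxaborolan-2-yl)-20-norgibberell-16-ene-7,19-dioic acid 19,10-lactone | C=C1C[C@]23C[C@@]1(O)CC[C@H]2[C@@]12OC(=O)[C@@](C)([C@H]1[C@@H]3C(=O)O)[C@@H](B4OC(C)(C)C(C)(C)O4)CC2=O
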